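**Retrosynthetic overview**
- Target 14 comes from the 2,4-cis flavan-4-ol 12 by oxidation at C4 and desilylation; C4 is a sacrificial stereocentre and only C2 is kept.
- The strategy rests on ring C: O1–C8a–C4a–C4 (the phenol oxygen, two ring-A carbons and the formyl carbon of salicylaldehyde 2) wraps around C2–C3 (the vinyl carbons of ring-B styrene 10). Both O1–C2 and C3–C4 are therefore cut in one chiral-acid-catalysed formal oxa-[4+2].
- Styrene 10 comes from aldehyde 9 by Wittig methylenation; ring D of 9 comes from aryl propargyl ether 7 by Claisen rearrangement and electrocyclisation; the prenyl group comes from ortho-C-prenylation of 4-hydroxybenzaldehyde.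
- Aldehyde 2 comes from 2,4-dihydroxybenzaldehyde by selective 4-O-silylation.
- Ring order: rings A and B are purchased, ring D is formed in step 4 and ring C last, in step 6.

Key step: step 6

Assumption: the absolute sense of induction of the confined acid cannot be assigned in advance, so "(S,S)-IDPi" denotes the catalyst antipode that screening shows to direct the styrene to the Re face of the formyl carbon of 2 (giving the 4R carbinol); its mirror image is equally accessible.

**Route**

Step 1
Reactants: 1 2,4-dihydroxybenzaldehyde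
Product: 2 4-(tert-butyldimethylsilyloxy)-2-hydroxybenzaldehyde
Conditions: TBSCl (1.05 equiv), imidazole, CH2Cl2, 0 °C
Reagents that add atoms: tert-butyldimethylsilyl chloride, CC(C)(C)[Si](C)(C)Cl
Why: Chemoselective O-silylation, because the 2-hydroxyl is held in a hydrogen bond to the adjacent formyl oxygen while the 4-hydroxyl is free and more acidic.

Step 2
Reactants: 3 4-hydroxybenzaldehyde; 4 prenyl bromide (1-bromo-3-methylbut-2-ene)
Product: 5 4-hydroxy-3-(3-methylbut-2-en-1-yl)benzaldehyde
Conditions: KOH (aq.), rt; chromatographic separation from the O-prenyl ether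
Reagents that add atoms: none
Why: Ortho-C-allylation of an ambident phenoxide in water, where solvation of the oxygen steers the prenyl electrophile to the adjacent ring carbon and the para position is blocked by the formyl group.

Step 3
Reactants: 5 4-hydroxy-3-(3-methylbut-2-en-1-yl)benzaldehyde; 6 3-chloro-3-methylbut-1-yne
Product: 7 4-[(2-methylbut-3-yn-2-yl)oxy]-3-(3-methylbut-2-en-1-yl)benzaldehyde
Conditions: DBU, CuCl2 (cat.), MeCN, 0 °C to rt
Reagents that add atoms: none
Why: Copper-catalysed O-propargylation of a phenol with a tertiary propargylic chloride, the standard entry to aryl 1,1-dimethylpropargyl ethers and well suited to electron-poor phenols.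

Step 4
Reactants: 7 4-[(2-methylbut-3-yn-2-yl)oxy]-3-(3-methylbut-2-en-1-yl)benzaldehyde
Product: 9 2,2-dimethyl-8-(3-methylbut-2-en-1-yl)-2H-chromene-6-carbaldehyde, via ortho-allenylphenol 8 (not isolated)
Conditions: PhNEt2, 190 °C
Reagents that add atoms: none
Why: Aromatic propargyl Claisen rearrangement to the only free ortho carbon, tautomerisation to allenylphenol 8, 1,5-hydrogen shift and oxa-6π electrocyclisation close ring D as the 2,2-dimethyl-2H-chromene.

Step 5
Reactants: 9 2,2-dimethyl-8-(3-methylbut-2-en-1-yl)-2H-chromene-6-carbaldehyde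
Product: 10 6-ethenyl-2,2-dimethyl-8-(3-methylbut-2-en-1-yl)-2H-chromene
Conditions: Ph3PCH3Br, KOtBu, THF, 0 °C to rt; product stored cold with BHT and used promptly
Reagents that add atoms: methyltriphenylphosphonium bromide, C[P+](c1ccccc1)(c1ccccc1)c1ccccc1.[Br-]
Why: Wittig methylenation of an aromatic aldehyde with the non-stabilised ylide, which touches no other group in 9.

Step 6
Reactants: 2 4-(tert-butyldimethylsilyloxy)-2-hydroxybenzaldehyde; 10 6-ethenyl-2,2-dimethyl-8-(3-methylbut-2-en-1-yl)-2H-chromene
Product: 12 (2R,4R)-7-(tert-butyldimethylsilyloxy)-2-[2,2-dimethyl-8-(3-methylbut-2-en-1-yl)-2H-chromen-6-yl]chroman-4-ol, via open benzylic cation 11 (not isolated)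
Conditions: (S,S)-IDPi (BINOL-derived imidodiphosphorimidate acid, N-triflyl, 3,3'-diaryl; 5 mol %), 4 Å MS, CH2Cl2/toluene, −60 to −40 °C, 10 added slowly to 2 (1.5 equiv); Et3N quench at −40 °C
Reagents that add atoms: none
Why: Proposed new method: the confined chiral acid protonates the formyl oxygen of 2, the most basic site present, to give a hydroxy-substituted ortho-quinone methide/carboxonium ion pair; the unhindered CH2 terminus of styrene 10 adds to the formyl carbon (C3–C4 bond) and the resulting benzylic cation 11, stabilised by the para oxygen of ring B, is captured by the phenolic oxygen (O1–C2 bond), releasing the catalyst without any by-product. The closest known reaction types are acid-mediated [4+2] annulations of salicylaldehyde-derived ortho-quinone methides (acetal or orthoformate activation) with styrenes, confined-acid-catalysed asymmetric intermolecular Prins reactions of styrenes with aldehydes, and chiral phosphoric-acid-type ortho-quinone methide cycloadditions. Ring C closes in a formal hetero-[4+2] that is 6-endo with respect to the styrene C=C, the O1–C2 bond itself forming by 6-exo-trig capture of the para-quinone-methide-like cation. C4 is set by the chiral counter-anion, which shields the Si face of the formyl carbon so that Re-face attack gives 4R; C2 is set by the substrate, since closure through a half-chair with the C4 hydroxyl and the aryl group both pseudo-equatorial gives the 2,4-cis ring and hence 2R, and any reversible C2–O1 ionisation only re-equilibrates C2 against the fixed C4 towards the same cis isomer. The step needs chemoselectivity for the vinyl group, secured by its para-oxygen activation and open terminal carbon, whereas the ring-D alkene is flanked by the gem-dimethyl carbon and the prenyl alkene would give a non-benzylic cation; slow addition of 10 to excess 2 at low temperature and the cold amine quench limit styrene oligomerisation and ionisation of the product carbinol.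

Step 7
Reactants: 12 (2R,4R)-7-(tert-butyldimethylsilyloxy)-2-[2,2-dimethyl-8-(3-methylbut-2-en-1-yl)-2H-chromen-6-yl]chroman-4-ol
Product: 13 (2R)-7-(tert-butyldimethylsilyloxy)-2-[2,2-dimethyl-8-(3-methylbut-2-en-1-yl)-2H-chromen-6-yl]chroman-4-one
Conditions: Dess–Martin periodinane, NaHCO3, CH2Cl2, 0 °C
Reagents that add atoms: none
Why: Dess–Martin oxidation of the secondary benzylic alcohol under bicarbonate buffer avoids both acid ionisation of the carbinol and base-induced retro-oxa-Michael opening, so C2 is untouched while the C4 stereocentre is deliberately erased.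

Step 8
Reactants: 13 (2R)-7-(tert-butyldimethylsilyloxy)-2-[2,2-dimethyl-8-(3-methylbut-2-en-1-yl)-2H-chromen-6-yl]chroman-4-one
Product: 14 ent-abyssinone III, (2R)-7-hydroxy-2-[2,2-dimethyl-8-(3-methylbut-2-en-1-yl)-2H-chromen-6-yl]chroman-4-one
Conditions: HF·pyridine, pyridine, THF, 0 °C to rt; pH 7 buffer work-up
Reagents that add atoms: none
Why: Fluoride cleavage of the aryl silyl ether (Si–F bond formation) under weakly acidic buffered conditions generates neither phenoxide nor enolate, so the flavanone should not racemise at C2 through the ring-opened chalcone.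

**Compound list**
1 | 2,4-dihydroxybenzaldehyde | O=Cc1ccc(O)cc1O | starting material
2 | 4-(tert-butyldimethylsilyloxy)-2-hydroxybenzaldehyde | O=Cc1ccc(O[Si](C)(C)C(C)(C)C)cc1O | intermediate
3 | 4-hydroxybenzaldehyde | O=Cc1ccc(O)cc1 | starting material
4 | prenyl bromide (1-bromo-3-methylbut-2-ene) | CC(C)=CCBr | starting material
5 | 4-hydroxy-3-(3-methylbut-2-en-1-yl)benzaldehyde | O=Cc1ccc(O)c(CC=C(C)C)c1 | intermediate
6 | 3-chloro-3-methylbut-1-yne | CC(C)(Cl)C#C | starting material
7 | 4-[(2-methylbut-3-yn-2-yl)oxy]-3-(3-methylbut-2-en-1-yl)benzaldehyde | O=Cc1ccc(OC(C)(C)C#C)c(CC=C(C)C)c1 | intermediate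
8 | 4-hydroxy-3-(3-methylbuta-1,2-dien-1-yl)-5-(3-methylbut-2-en-1-yl)benzaldehyde (ortho-allenylphenol, not isolated) | O=Cc1cc(CC=C(C)C)c(O)c(C=C=C(C)C)c1 | intermediate
9 | 2,2-dimethyl-8-(3-methylbut-2-en-1-yl)-2H-chromene-6-carbaldehyde | O=Cc1cc(CC=C(C)C)c2OC(C)(C)C=Cc2c1 | intermediate
10 | 6-ethenyl-2,2-dimethyl-8-(3-methylbut-2-en-1-yl)-2H-chromene | C=Cc1cc(CC=C(C)C)c2OC(C)(C)C=Cc2c1 | intermediate
11 | (3R)-1-[2,2-dimethyl-8-(3-methylbut-2-en-1-yl)-2H-chromen-6-yl]-3-hydroxy-3-[2-hydroxy-4-(tert-butyldimethylsilyloxy)phenyl]propan-1-ylium, ion pair with the catalyst anion (open benzylic cation, not isolated) | CC(C)=CCc1cc([CH+]C[C@@H](O)c3ccc(O[Si](C)(C)C(C)(C)C)cc3O)cc2c1OC(C)(C)C=C2 | intermediate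
12 | (2R,4R)-7-(tert-butyldimethylsilyloxy)-2-[2,2-dimethyl-8-(3-methylbut-2-en-1-yl)-2H-chromen-6-yl]chroman-4-ol (2,4-cis) | CC(C)=CCc1cc([C@H]2C[C@@H](O)c3ccc(O[Si](C)(C)C(C)(C)C)cc3O2)cc2c1OC(C)(C)C=C2 | intermediate
13 | (2R)-7-(tert-butyldimethylsilyloxy)-2-[2,2-dimethyl-8-(3-methylbut-2-en-1-yl)-2H-chromen-6-yl]chroman-4-one | CC(C)=CCc1cc([C@H]2CC(=O)c3ccc(O[Si](C)(C)C(C)(C)C)cc3O2)cc2c1OC(C)(C)C=C2 | intermediate
14 | ent-abyssinone III, (2R)-7-hydroxy-2-[2,2-dimethyl-8-(3-methylbut-2-en-1-yl)-2H-chromen-6-yl]chroman-4-one | CC(C)=CCc1cc([C@H]2CC(=O)c3ccc(O)cc3O2)cc2c1OC(C)(C)C=C2 | target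

**Step count**
Total: 8 steps. Longest linear sequence: 7 steps (3 → 5 → 7 → 9 → 10 → 12 → 13 → 14; steps 2 to 8).

**Steps most likely to fail**

1. Step 6 (proposed new method). Facial discrimination at the formyl carbon may be insufficient, the electron-rich styrene may oligomerise under the strong acid, the newly formed benzylic carbinol may ionise, or the acid may engage the prenyl or ring-D alkene. The fallback uses known chemistry, sets out from aldehyde 9 and returns at 12. Aldehyde 9 would be condensed with 2',4'-dihydroxyacetophenone (KOH, aq. EtOH; Claisen–Schmidt) to the 2'-hydroxychalcone F1. NaOAc in refluxing EtOH would cyclise this by oxa-Michael addition to the racemic 7-hydroxyflavanone F2, and silylation (TBSCl, imidazole, CH2Cl2) would give the racemic silyl ether F3. A kinetic resolution by asymmetric transfer hydrogenation (RuCl[(R,R)-TsDPEN](p-cymene), HCO2H/Et3N, rt) would then reduce the (2R)-enantiomer to the cis carbinol 12. The catalyst antipode is chosen by analogy with aryl ketone reductions to deliver the 4R carbinol, and the unreacted (2S)-ketone is separated. The route continues from 12 with steps 7 and 8.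

2. Step 2. O-alkylation and double alkylation of the phenoxide may outcompete mono-ortho-C-prenylation, leaving little 5. The fallback sets out from 3 and returns at 9, installing the prenyl group last by cross-coupling. Compound 3 would be brominated (Br2, AcOH) to 3-bromo-4-hydroxybenzaldehyde F4 and etherified with 6 (DBU, CuCl2 cat., MeCN) to the bromo propargyl ether F5. Thermal rearrangement (PhNEt2, 190 °C) would give 8-bromo-2,2-dimethyl-2H-chromene-6-carbaldehyde F6. A Stille coupling with tributyl(3-methylbut-2-en-1-yl)stannane (Pd(PPh3)4, zerovalent palladium, DMF, 90 °C) would then give 9.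

3. Step 8. Adventitious base or free fluoride may open the flavanone to the chalcone and erode configuration at C2, or the aryl silyl ether may cleave too slowly under the mild acidic fluoride. The fallback sets out from 12 and returns at 14, reversing the order so that fluoride never meets the flavanone. Compound 12 would be desilylated first (TBAF, THF, 0 °C), when no carbonyl is present, to (2R,4R)-2-[2,2-dimethyl-8-(3-methylbut-2-en-1-yl)-2H-chromen-6-yl]chromane-4,7-diol F7. The benzylic 4-hydroxyl would then be oxidised chemoselectively with activated MnO2 in CH2Cl2 at rt to give 14 directly.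

**Further compounds**
F1 | step 6 | (E)-1-(2,4-dihydroxyphenyl)-3-[2,2-dimethyl-8-(3-methylbut-2-en-1-yl)-2H-chromen-6-yl]prop-2-en-1-one | O=C(/C=C/c1cc(CC=C(C)C)c2OC(C)(C)C=Cc2c1)c1ccc(O)cc1O
F2 | step 6 | racemic 7-hydroxy-2-[2,2-dimethyl-8-(3-methylbut-2-en-1-yl)-2H-chromen-6-yl]chroman-4-one | CC(C)=CCc1cc(C2CC(=O)c3ccc(O)cc3O2)cc2c1OC(C)(C)C=C2
F3 | step 6 | racemic 7-(tert-butyldimethylsilyloxy)-2-[2,2-dimethyl-8-(3-methylbut-2-en-1-yl)-2H-chromen-6-yl]chroman-4-one | CC(C)=CCc1cc(C2CC(=O)c3ccc(O[Si](C)(C)C(C)(C)C)cc3O2)cc2c1OC(C)(C)C=C2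
F4 | step 2 | 3-bromo-4-hydroxybenzaldehyde | O=Cc1ccc(O)c(Br)c1
F5 | step 2 | 3-bromo-4-[(2-methylbut-3-yn-2-yl)oxy]benzaldehyde | O=Cc1ccc(OC(C)(C)C#C)c(Br)c1
F6 | step 2 | 8-bromo-2,2-dimethyl-2H-chromene-6-carbaldehyde | O=Cc1cc(Br)c2OC(C)(C)C=Cc2c1
F7 | step 8 | (2R,4R)-2-[2,2-dimethyl-8-(3-methylbut-2-en-1-yl)-2H-chromen-6-yl]chromane-4,7-diol | CC(C)=CCc1cc([C@H]2C[C@@H](O)c3ccc(O)cc3O2)cc2c1OC(C)(C)C=C2
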